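The nine-membered carbocycle (C4a, C5–C11, C11a) carries the methylidene carbon C11 and the C8–C9 epoxide separated only by C10; that 1,3-pattern is what a cleaved cyclobutane C8–C9–C10–C11 leaves. The ring is therefore made by expanding a cycloheptanone by two carbons: a strain-driven Grob fragmentation breaks the shared C8–C11 bond of a cis-fused bicyclo[5.2.0]nonane and delivers, in one operation, the C11 ketone and the (Z)-C8=C9 alkene next to the preset C7 carbinol. The precursor is a tertiary C11 cyclobutanol with a C9 mesylate cis to C7, a C7 silyl ether, and C1/C3 tied up as a trans-fused cyclic ethyl acetal.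

Key step: step 11

Remarks on the chemistry
- Locants follow the target throughout: C1 (OCH2), O2, C3 (acetal CH), C4, C4a and C11a (ring fusion), C5–C11 (carbocycle; C7 carbinol, C8/C9 epoxide, C11 methylidene), C12–C15 (side chain).
- Assumption: of the two pseudoenantiomeric cinchona-derived primary amines (from quinine or from quinidine), the one that gives (2S,3S)-2 is used in step 1.
- Assumption: compounds 10–20 are written as the C3 anomer with axial ethoxy; the other anomer would react in the same way and both converge at 22.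
- The lactol carbon C3 in 21, 35 and 36 and the transient centres C4/C12 in 32 and 33 are left undefined in the SMILES, because they are mixtures that converge.
- The other cis-fused diastereomer of 13 (ketene addition to the opposite face) would also converge on 19, because C8, C9 and C11 all become trigonal in step 11.

Step 1
Reactants: 1 3-methylcyclohept-2-en-1-one
Product: 2 (2S,3S)-2,3-epoxy-3-methylcycloheptan-1-one
Conditions: 9-amino-9-deoxy-epi-cinchona amine (10 mol%), CF3CO2H (20 mol%), 50% aq. H2O2, 1,4-dioxane, 50 °C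
Reagents that add atoms: hydrogen peroxide, OO
Why: Iminium-activated nucleophilic (Weitz–Scheffer-type) epoxidation under chiral primary-amine catalysis should add hydroperoxide to one enantioface of the enone, so the catalyst fixes the oxygen-bearing quaternary centre C7 (and C8), the cis fusion of the epoxide being enforced by the ring.

Step 2
Reactants: 2 (2S,3S)-2,3-epoxy-3-methylcycloheptan-1-one
Product: 3 (3S)-3-hydroxy-3-methylcycloheptan-1-one
Conditions: SmI2 (2.2 equiv), THF/MeOH, −90 °C
Reagents that add atoms: none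
Why: Two single-electron transfers cleave the Cα–O bond of the α,β-epoxy ketone and methanol protonates the enolate (reductive epoxide opening), which leaves the C7 carbinol untouched at a temperature where β-elimination and retro-aldol cleavage are slow.

Step 3
Reactants: 3 (3S)-3-hydroxy-3-methylcycloheptan-1-one
Product: 4 (3S)-3-[(tert-butyldimethylsilyl)oxy]-3-methylcycloheptan-1-one
Conditions: t-BuMe2SiOTf, 2,6-lutidine, CH2Cl2, −78 → 0 °C
Reagents that add atoms: tert-butyldimethylsilyl trifluoromethanesulfonate, CC(C)(C)[Si](C)(C)OS(=O)(=O)C(F)(F)F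
Why: Silyl triflate with a hindered base silylates the tertiary alcohol quickly (silyl ether formation), which shuts off retro-aldol and oxa-Michael pathways and gives a group that should survive every later acidic and basic step.

Step 4
Reactants: 4 (3S)-3-[(tert-butyldimethylsilyl)oxy]-3-methylcycloheptan-1-one
Product: 6 (6S)-6-[(tert-butyldimethylsilyl)oxy]-6-methylcyclohept-2-en-1-one, via trimethylsilyl enol ether 5 (not isolated)
Conditions: LiN(i-Pr)2, Me3SiCl, THF, −78 °C; then Pd(OAc)2 (1.05 equiv), MeCN, rt
Reagents that add atoms: none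
Why: Kinetic deprotonation should take place at the unhindered C11a methylene and not at C8, which is neopentyl to the C7 quaternary carbon, and Saegusa–Ito oxidation of the silyl enol ether then gives the C11a=C4a enone.

Step 5
Reactants: 6 (6S)-6-[(tert-butyldimethylsilyl)oxy]-6-methylcyclohept-2-en-1-one; 7 (Z)-1-bromo-2-ethoxyethene
Product: 10 C3 ethyl acetal ketone, via lithium enolate 8 (not isolated), via hydroxy enol ether 9 (not isolated)
Conditions: 7, t-BuLi (2 equiv), Et2O, −78 °C; CuBr·SMe2 (0.5 equiv); 6, −78 °C; CH2O (gas, from paraformaldehyde), −78 → −40 °C; aq. NH4Cl; then pyridinium p-toluenesulfonate (5 mol%), CH2Cl2, 0 °C → rt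
Reagents that add atoms: formaldehyde, C=O
Why: Conjugate addition of the alkenyl cuprate (an acetaldehyde enolate equivalent) should occur anti to the pseudoaxial C7 silyloxy group of the chair-like cycloheptenone, that is cis to the C7 methyl, the regiodefined enolate is hydroxymethylated anti to the new C4a substituent (aldol reaction), and acid-catalysed addition of the new hydroxyl to the enol ether closes the six-membered acetal, the ethoxy group settling axial under the anomeric effect.

Step 6
Reactants: 10 C3 ethyl acetal ketone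
Product: 11 C11 trimethylsilyl enol ether (C8=C11)
Conditions: LiN(i-Pr)2, Me3SiCl (in situ quench), THF, −78 °C
Reagents that add atoms: chlorotrimethylsilane, C[Si](C)(C)Cl
Why: Kinetic silyl enol ether formation should remove a proton of the C8 methylene in preference to the single, more encumbered C11a methine proton.

Step 7
Reactants: 11 C11 trimethylsilyl enol ether (C8=C11); 12 trichloroacetyl chloride
Product: 13 dichlorocyclobutanone
Conditions: 12, activated Zn, POCl3, Et2O, 0 °C → rt
Reagents that add atoms: none
Why: Dichloroketene made by zinc dechlorination undergoes the thermal [2+2] cycloaddition with the electron-rich silyl enol ether, its carbonyl carbon bonding to the nucleophilic C8 and the CCl2 carbon to the oxygenated C11, which gives the cis-fused cyclobutanone on the face anti to the C11a–C1 bond and the C7 silyloxy group.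

Step 8
Reactants: 13 dichlorocyclobutanone
Product: 14 cyclobutanone
Conditions: Bu3SnH (2.4 equiv), azobis(isobutyronitrile) (cat.), toluene, 80 °C
Reagents that add atoms: none
Why: Radical chain dechlorination removes both α-chlorines under neutral conditions that should not open the β-silyloxy cyclobutanone by retro-aldol cleavage.

Step 9
Reactants: 14 cyclobutanone
Product: 16 cyclobutane-1,3-diol, via C9 alcohol C11 trimethylsilyl ether 15 (not isolated)
Conditions: NaBH4, MeOH/THF, −40 °C; then K2CO3, 0 °C → rt
Reagents that add atoms: none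
Why: Borohydride should attack the cyclobutanone from the convex face of the cis-fused bicycle, anti to the seven-membered ring and its C7 quaternary carbon, which places the C9 hydroxyl cis to C7 (hydride reduction), and carbonate in methanol then cleaves the labile trimethylsilyl ether while the tert-butyldimethylsilyl ether stays.

Step 10
Reactants: 16 cyclobutane-1,3-diol
Product: 17 C11 hydroxy C9 mesylate
Conditions: MeSO2Cl (1.2 equiv), pyridine, CH2Cl2, 0 °C
Reagents that add atoms: methanesulfonyl chloride, CS(=O)(=O)Cl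
Why: Sulfonylation in pyridine is selective for the secondary cyclobutanol over the tertiary ring-fusion alcohol.

Step 11
Reactants: 17 C11 hydroxy C9 mesylate
Product: 19 nine-membered (Z)-β,γ-unsaturated C11 ketone, via potassium alkoxide 18 (not isolated)
Conditions: KOt-Bu (1.1 equiv), THF, 0 °C; pH 7 phosphate buffer
Reagents that add atoms: none
Why: Deprotonation of the C11 carbinol gives alkoxide 18, whose oxygen lone pair becomes the C11=O π bond while the C8–C11 σ bond becomes the C8=C9 π bond and mesylate leaves from C9; no σ bond is formed. This is a Grob (Wharton-type) fragmentation of a cyclic 1,3-hydroxy sulfonate, the sulfonate counterpart of the known retro-aldol two-carbon ring expansion of silyl enol ether–ketene adducts, which cleaves the same ring-fusion bond. The nine-membered ring is not closed by a cyclisation but arises by ring expansion when the bond shared by the four- and seven-membered rings is cut, the strain of the cyclobutane paying for the medium ring. No stereocentre is created (C8, C9 and C11 become trigonal); the alkene geometry is set by the C9 mesylate being cis to C7, so that rotation towards the antiperiplanar arrangement of the C8–C11 and C9–O bonds brings C7 and C10 to the same side and gives the (Z)-alkene. The step needs cleavage of C8–C11 in preference to the equally aligned C10–C11 bond, which the substrate should secure because C8–C11 is the more substituted, more strained fusion bond and its cleavage gives the disubstituted ring alkene instead of a vinyl group. A slight excess of base at 0 °C and a buffered quench should keep the β,γ-unsaturated ketone from conjugating, from epimerising at C11a and from β-elimination of O2.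

Step 12
Reactants: 19 nine-membered (Z)-β,γ-unsaturated C11 ketone
Product: 20 C11 methylidene ethyl acetal
Conditions: Cp2TiMe2 (3 equiv), toluene, 65 °C, dark
Reagents that add atoms: dimethyltitanocene, [CH3-].[CH3-].[Ti+4].c1cc[cH-]c1.c1cc[cH-]c1
Why: Petasis methylenation through the titanium methylidene is non-basic and so should convert the enolisable β,γ-unsaturated ketone into the 1,1-disubstituted alkene without moving the C8=C9 double bond or epimerising C11a.

Step 13
Reactants: 20 C11 methylidene ethyl acetal
Product: 21 lactol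
Conditions: AcOH/THF/H2O (3:1:1), 40 °C
Reagents that add atoms: water, O
Why: Mild aqueous acid hydrolyses the 2-alkoxyoxane acetal (as in tetrahydropyranyl ether cleavage) to the lactol while the tertiary silyl ether and the skipped diene are inert.

Step 14
Reactants: 21 lactol
Product: 22 δ-lactone
Conditions: 2,2,6,6-tetramethylpiperidin-1-oxyl (10 mol%), PhI(OAc)2 (1.5 equiv), CH2Cl2, rt
Reagents that add atoms: none
Why: Oxoammonium oxidation of the lactol gives the δ-lactone with C3 as the carbonyl and the O2–C1 bond intact, without touching the alkenes.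

Step 15
Reactants: 23 2,3-O-isopropylidene-D-erythronolactone
Product: 24 2-[(4R,5R)-5-(hydroxymethyl)-2,2-dimethyl-1,3-dioxolan-4-yl]propan-2-ol
Conditions: MeMgBr (3 equiv), THF, 0 °C → rt; aq. NH4Cl
Reagents that add atoms: methylmagnesium bromide, C[Mg]Br
Why: Double Grignard addition to the lactone carbonyl builds the C15 dimethyl carbinol and frees the C12 hydroxyl, the two stereocentres (future C13 and C14) coming unchanged from the chiral pool.

Step 16
Reactants: 24 2-[(4R,5R)-5-(hydroxymethyl)-2,2-dimethyl-1,3-dioxolan-4-yl]propan-2-ol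
Product: 25 (2R,3R)-4-methylpentane-1,2,3,4-tetrol
Conditions: Dowex 50W (sulfonic acid resin, H+ form), MeOH/H2O (9:1), 50 °C
Reagents that add atoms: none
Why: Acid-catalysed acetal hydrolysis removes the internal isopropylidene group so that O13 and O14 can afterwards be told apart.

Step 17
Reactants: 25 (2R,3R)-4-methylpentane-1,2,3,4-tetrol
Product: 26 (1R)-1-[(4R)-2,2-dimethyl-1,3-dioxolan-4-yl]-2-methylpropane-1,2-diol
Conditions: 2-methoxypropene (1.05 equiv), pyridinium p-toluenesulfonate (5 mol%), DMF, 0 °C; Et3N
Reagents that add atoms: 2-methoxypropene, COC(C)=C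
Why: Kinetic acetonide formation starts at the primary hydroxyl and closes onto O13 (acetalisation), which should give the terminal dioxolane and leave the C14/C15 diol free.

Step 18
Reactants: 26 (1R)-1-[(4R)-2,2-dimethyl-1,3-dioxolan-4-yl]-2-methylpropane-1,2-diol
Product: 27 bis(tert-butyldimethylsilyl) ether of 26
Conditions: t-BuMe2SiOTf (3 equiv), 2,6-lutidine, CH2Cl2, 0 °C → rt
Reagents that add atoms: tert-butyldimethylsilyl trifluoromethanesulfonate, CC(C)(C)[Si](C)(C)OS(=O)(=O)C(F)(F)F
Why: The silyl triflate silylates both the hindered secondary and the tertiary hydroxyl (silyl ether formation), giving fluoride-labile protection that keeps O14 and O15 out of the later acetalisation.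

Step 19
Reactants: 27 bis(tert-butyldimethylsilyl) ether of 26
Product: 28 (2R,3R)-3,4-bis[(tert-butyldimethylsilyl)oxy]-4-methylpentane-1,2-diol
Conditions: pyridinium p-toluenesulfonate (0.3 equiv), MeOH, 45 °C
Reagents that add atoms: none
Why: Acid-catalysed transacetalisation with methanol should cleave the terminal acetonide much faster than the hindered tert-butyldimethylsilyl ethers.

Step 20
Reactants: 28 (2R,3R)-3,4-bis[(tert-butyldimethylsilyl)oxy]-4-methylpentane-1,2-diol
Product: 29 C12/C13 bis(triethylsilyl) ether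
Conditions: Et3SiCl (2.4 equiv), imidazole, DMF, 0 °C → rt
Reagents that add atoms: chlorotriethylsilane, CC[Si](Cl)(CC)CC
Why: Standard silylation caps the primary and the C13 secondary hydroxyl as acid-labile triethylsilyl ethers.

Step 21
Reactants: 29 C12/C13 bis(triethylsilyl) ether
Product: 30 (2S,3R)-3,4-bis[(tert-butyldimethylsilyl)oxy]-4-methyl-2-[(triethylsilyl)oxy]pentanal
Conditions: (COCl)2, DMSO, CH2Cl2, −78 → −40 °C; Et3N, −78 → 0 °C
Reagents that add atoms: none
Why: Under Swern conditions the chlorosulfonium species attacks the unhindered primary triethylsilyl ether directly, so the C12 aldehyde should form in one operation while the secondary C13 triethylsilyl ether stays (Swern oxidation of a primary silyl ether).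

Step 22
Reactants: 22 δ-lactone; 30 (2S,3R)-3,4-bis[(tert-butyldimethylsilyl)oxy]-4-methyl-2-[(triethylsilyl)oxy]pentanal
Product: 32 aldol adduct, via lithium lactone enolate 31 (not isolated)
Conditions: LiN(i-Pr)2 (1.05 equiv), THF, −78 °C; then 30, −78 °C; aq. NH4Cl
Reagents that add atoms: none
Why: The lithium enolate of the δ-lactone adds to the aldehyde (aldol addition) to form the C4–C12 bond; the two new centres C4 and C12 arise as a mixture that does not matter because both become trigonal in the next step.

Step 23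
Reactants: 32 aldol adduct
Product: 34 (Z)-alkylidene lactone, via C12 mesylate 33 (not isolated)
Conditions: MeSO2Cl, Et3N, CH2Cl2, 0 °C; then 1,8-diazabicyclo[5.4.0]undec-7-ene, 0 °C
Reagents that add atoms: none
Why: Mesylation and base-induced E1cB elimination give the α-alkylidene lactone, and the (Z)-isomer with C13 on the carbonyl side should be favoured because the alternative places C13 against the equatorial C4a–C5 bond of the trans-fused ring (allylic 1,3-strain).

Step 24
Reactants: 34 (Z)-alkylidene lactone
Product: 35 (Z)-alkylidene lactol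
Conditions: i-Bu2AlH (1.3 equiv), CH2Cl2, −78 °C; aq. potassium sodium tartrate
Reagents that add atoms: none
Why: The aluminium hydride reduces the conjugated lactone in the 1,2-sense and stops at the stable aluminium hemiacetal at −78 °C, which gives the lactol.

Step 25
Reactants: 35 (Z)-alkylidene lactol
Product: 37 tris(silyl) bicyclic acetal, via C13 hydroxy lactol 36 (not isolated)
Conditions: HF·pyridine, pyridine, THF, 0 °C; aq. NaHCO3; then pyridinium p-toluenesulfonate (10 mol%), 4 Å molecular sieves, CH2Cl2, 0 °C
Reagents that add atoms: none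
Why: Buffered HF cleaves the secondary allylic triethylsilyl ether selectively, and under mild acid the lactol ionises to the allylic oxocarbenium ion, which the cis-disposed O13 captures in a 5-exo-trig acetalisation to the 2,5-dihydrofuran; the flat five-membered ring forces O13 equatorial on the chair-like oxane, so C3 forms with H3 cis to H4a (3S) under thermodynamic control, and the still silylated O14 cannot compete.

Step 26
Reactants: 37 tris(silyl) bicyclic acetal
Product: 38 triol diene
Conditions: Bu4NF (6 equiv), THF, 50 °C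
Reagents that add atoms: none
Why: Fluoride-mediated desilylation removes the three tert-butyldimethylsilyl groups, the tertiary ones requiring gentle heating, under basic conditions that the bis-acetal should tolerate.

Step 27
Reactants: 38 triol diene
Product: 39 CNP0281409.2 (target)
Conditions: VO(acac)2 (5 mol%), t-BuOOH (1.2 equiv, decane), 2,6-lutidine (0.2 equiv), CH2Cl2, 0 °C
Reagents that add atoms: tert-butyl hydroperoxide, CC(C)(C)OO
Why: Vanadium-catalysed hydroxyl-directed epoxidation is far faster for the allylic C7 alcohol than for the homoallylic C14 alcohol or the undirected C11 methylidene, and oxygen is delivered to the C8=C9 face on which the C7 hydroxyl lies near the alkene plane with the C7 methyl turned away from C10, which should set C8 and C9 as in the target.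

Compound list
1 | 3-methylcyclohept-2-en-1-one | CC1=CC(=O)CCCC1 | starting material
2 | (2S,3S)-2,3-epoxy-3-methylcycloheptan-1-one | O=C1[C@H]2O[C@@]2(C)CCCC1 | intermediate
3 | (3S)-3-hydroxy-3-methylcycloheptan-1-one | O=C1C[C@@](C)(O)CCCC1 | intermediate
4 | (3S)-3-[(tert-butyldimethylsilyl)oxy]-3-methylcycloheptan-1-one | O=C1C[C@@](C)(O[Si](C)(C)C(C)(C)C)CCCC1 | intermediate
5 | (6S)-6-[(tert-butyldimethylsilyl)oxy]-6-methyl-1-[(trimethylsilyl)oxy]cyclohept-1-ene | C[Si](C)(C)OC1=CCCC[C@](C)(O[Si](C)(C)C(C)(C)C)C1 | intermediate (not isolated)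
6 | (6S)-6-[(tert-butyldimethylsilyl)oxy]-6-methylcyclohept-2-en-1-one | O=C1C[C@@](C)(O[Si](C)(C)C(C)(C)C)CCC=C1 | intermediate
7 | (Z)-1-bromo-2-ethoxyethene | Br/C=C\OCC | starting material
8 | lithium enolate (C11–OLi, C11=C11a) of the conjugate adduct; C4a (Z)-2-ethoxyvinyl cis to the C7 methyl | [Li]OC1=C[C@@H](/C=C\OCC)CC[C@](C)(O[Si](C)(C)C(C)(C)C)C1 | intermediate (not isolated)
9 | (2S,3R,6S)-6-[(tert-butyldimethylsilyl)oxy]-3-[(Z)-2-ethoxyethenyl]-2-(hydroxymethyl)-6-methylcycloheptan-1-one | O=C1C[C@@](C)(O[Si](C)(C)C(C)(C)C)CC[C@H](/C=C\OCC)[C@H]1CO | intermediate (not isolated)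
10 | C3 ethyl acetal ketone: cycloheptanone (C11=O) trans-fused at C4a/C11a to an oxane (O2, C1, C3, C4) with axial ethoxy at C3; C7 methyl cis to C4, C7 OSi(t-Bu)Me2 | O=C1C[C@@](C)(O[Si](C)(C)C(C)(C)C)CC[C@@H]2C[C@@H](OCC)OC[C@@H]12 | intermediate
11 | C11 trimethylsilyl enol ether of 10 with the C8=C11 double bond | C[Si](C)(C)OC1=C[C@@](C)(O[Si](C)(C)C(C)(C)C)CC[C@@H]2C[C@@H](OCC)OC[C@@H]12 | intermediate
12 | trichloroacetyl chloride | ClC(=O)C(Cl)(Cl)Cl | starting material
13 | dichlorocyclobutanone: cis-fused bicyclo[5.2.0]nonane with C9=O, C10Cl2, C11 OSiMe3; four-membered ring on the face of the C7 methyl | C[Si](C)(C)O[C@@]12C(Cl)(Cl)C(=O)[C@@H]1[C@@](C)(O[Si](C)(C)C(C)(C)C)CC[C@@H]3C[C@@H](OCC)OC[C@@H]23 | intermediate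
14 | cyclobutanone: as 13 with C10H2 | C[Si](C)(C)O[C@@]12CC(=O)[C@@H]1[C@@](C)(O[Si](C)(C)C(C)(C)C)CC[C@@H]3C[C@@H](OCC)OC[C@@H]23 | intermediate
15 | C9 alcohol (hydroxyl cis to C7) with C11 OSiMe3 | C[Si](C)(C)O[C@@]12C[C@H](O)[C@@H]1[C@@](C)(O[Si](C)(C)C(C)(C)C)CC[C@@H]3C[C@@H](OCC)OC[C@@H]23 | intermediate (not isolated)
16 | cyclobutane-1,3-diol: C11 tertiary hydroxyl, C9 secondary hydroxyl cis to C7 | O[C@@]12C[C@H](O)[C@@H]1[C@@](C)(O[Si](C)(C)C(C)(C)C)CC[C@@H]3C[C@@H](OCC)OC[C@@H]23 | intermediate
17 | key-step precursor: cis-fused bicyclo[5.2.0]nonanol with C11 hydroxyl, C9 mesylate cis to C7, C7 OSi(t-Bu)Me2, C1/C3 cyclic ethyl acetal | O[C@@]12C[C@H](OS(C)(=O)=O)[C@@H]1[C@@](C)(O[Si](C)(C)C(C)(C)C)CC[C@@H]3C[C@@H](OCC)OC[C@@H]23 | intermediate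
18 | potassium C11 alkoxide of 17 | [K+].[O-][C@@]12C[C@H](OS(C)(=O)=O)[C@@H]1[C@@](C)(O[Si](C)(C)C(C)(C)C)CC[C@@H]3C[C@@H](OCC)OC[C@@H]23 | intermediate (not isolated)
19 | key-step product: nine-membered C11 ketone with (Z)-C8=C9 next to the C7 silyl ether, trans-fused cyclic ethyl acetal | O=C1C/C=C\[C@@](C)(O[Si](C)(C)C(C)(C)C)CC[C@@H]2C[C@@H](OCC)OC[C@@H]12 | intermediate
20 | C11 methylidene analogue of 19 | C=C1C/C=C\[C@@](C)(O[Si](C)(C)C(C)(C)C)CC[C@@H]2C[C@@H](OCC)OC[C@@H]12 | intermediate
21 | lactol (C3 hemiacetal, both anomers) | C=C1C/C=C\[C@@](C)(O[Si](C)(C)C(C)(C)C)CC[C@@H]2CC(O)OC[C@@H]12 | intermediate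
22 | δ-lactone (C3=O, O2–C1), trans-fused to the nine-membered diene | C=C1C/C=C\[C@@](C)(O[Si](C)(C)C(C)(C)C)CC[C@@H]2CC(=O)OC[C@@H]12 | intermediate
23 | 2,3-O-isopropylidene-D-erythronolactone | C1[C@H]([C@@H](O2)C(=O)O1)OC2(C)C | starting material
24 | 2-[(4R,5R)-5-(hydroxymethyl)-2,2-dimethyl-1,3-dioxolan-4-yl]propan-2-ol | OC[C@H]1OC(C)(C)O[C@H]1C(C)(C)O | intermediate
25 | (2R,3R)-4-methylpentane-1,2,3,4-tetrol | OC[C@@H](O)[C@@H](O)C(C)(C)O | intermediate
26 | (1R)-1-[(4R)-2,2-dimethyl-1,3-dioxolan-4-yl]-2-methylpropane-1,2-diol | CC1(C)OC[C@@H](O1)[C@@H](O)C(C)(C)O | intermediate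
27 | bis(tert-butyldimethylsilyl) ether of 26 (O14 and O15 silylated) | CC1(C)OC[C@@H](O1)[C@@H](O[Si](C)(C)C(C)(C)C)C(C)(C)O[Si](C)(C)C(C)(C)C | intermediate
28 | (2R,3R)-3,4-bis[(tert-butyldimethylsilyl)oxy]-4-methylpentane-1,2-diol | OC[C@@H](O)[C@@H](O[Si](C)(C)C(C)(C)C)C(C)(C)O[Si](C)(C)C(C)(C)C | intermediate
29 | (2R,3R)-3,4-bis[(tert-butyldimethylsilyl)oxy]-4-methyl-1,2-bis[(triethylsilyl)oxy]pentane | CC[Si](CC)(CC)OC[C@@H](O[Si](CC)(CC)CC)[C@@H](O[Si](C)(C)C(C)(C)C)C(C)(C)O[Si](C)(C)C(C)(C)C | intermediate
30 | (2S,3R)-3,4-bis[(tert-butyldimethylsilyl)oxy]-4-methyl-2-[(triethylsilyl)oxy]pentanal | O=C[C@@H](O[Si](CC)(CC)CC)[C@@H](O[Si](C)(C)C(C)(C)C)C(C)(C)O[Si](C)(C)C(C)(C)C | intermediate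
31 | lithium enolate of lactone 22 (C3–OLi, C3=C4) | C=C1C/C=C\[C@@](C)(O[Si](C)(C)C(C)(C)C)CC[C@@H]2C=C(O[Li])OC[C@@H]12 | intermediate (not isolated)
32 | aldol adduct: lactone 22 carrying at C4 the C12 carbinol chain (C12 hydroxyl, C13 OSiEt3, C14 and C15 OSi(t-Bu)Me2); C4/C12 epimers | C=C1C/C=C\[C@@](C)(O[Si](C)(C)C(C)(C)C)CC[C@@H]2C(C(O)[C@@H](O[Si](CC)(CC)CC)[C@@H](O[Si](C)(C)C(C)(C)C)C(C)(C)O[Si](C)(C)C(C)(C)C)C(=O)OC[C@@H]12 | intermediate
33 | C12 mesylate of 32 | C=C1C/C=C\[C@@](C)(O[Si](C)(C)C(C)(C)C)CC[C@@H]2C(C(OS(C)(=O)=O)[C@@H](O[Si](CC)(CC)CC)[C@@H](O[Si](C)(C)C(C)(C)C)C(C)(C)O[Si](C)(C)C(C)(C)C)C(=O)OC[C@@H]12 | intermediate (not isolated)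
34 | (Z)-C4=C12 alkylidene lactone (C13 cis to the C3 carbonyl) | C=C1C/C=C\[C@@](C)(O[Si](C)(C)C(C)(C)C)CC[C@@H]2/C(=C/[C@@H](O[Si](CC)(CC)CC)[C@@H](O[Si](C)(C)C(C)(C)C)C(C)(C)O[Si](C)(C)C(C)(C)C)C(=O)OC[C@@H]12 | intermediate
35 | (Z)-alkylidene lactol (C3 hemiacetal) | C=C1C/C=C\[C@@](C)(O[Si](C)(C)C(C)(C)C)CC[C@@H]2/C(=C/[C@@H](O[Si](CC)(CC)CC)[C@@H](O[Si](C)(C)C(C)(C)C)C(C)(C)O[Si](C)(C)C(C)(C)C)C(O)OC[C@@H]12 | intermediate
36 | C13 hydroxy lactol | C=C1C/C=C\[C@@](C)(O[Si](C)(C)C(C)(C)C)CC[C@@H]2/C(=C/[C@@H](O)[C@@H](O[Si](C)(C)C(C)(C)C)C(C)(C)O[Si](C)(C)C(C)(C)C)C(O)OC[C@@H]12 | intermediate (not isolated)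
37 | tris(silyl) bicyclic acetal: target skeleton with (Z)-C8=C9 in place of the epoxide and O7, O14, O15 as tert-butyldimethylsilyl ethers | C=C1C/C=C\[C@@](C)(O[Si](C)(C)C(C)(C)C)CC[C@@H]2C3=C[C@H]([C@@H](O[Si](C)(C)C(C)(C)C)C(C)(C)O[Si](C)(C)C(C)(C)C)O[C@@H]3OC[C@@H]12 | intermediate
38 | triol diene (8,9-deoxy target) | C=C1C/C=C\[C@@](C)(O)CC[C@@H]2C3=C[C@H]([C@@H](O)C(C)(C)O)O[C@@H]3OC[C@@H]12 | intermediate
39 | CNP0281409.2 (3S,4aS,7S,8R,9R,11aR,13R,14R) | C=C1C[C@H]2O[C@H]2[C@@](C)(O)CC[C@@H]2C3=C[C@H]([C@@H](O)C(C)(C)O)O[C@@H]3OC[C@@H]12 | target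

Total step count: 27. Longest linear sequence: 20 steps (steps 1–14 and 22–27, from 3-methylcyclohept-2-en-1-one); the aldehyde 30 is made in 7 steps (15–21).

Steps most likely to fail

Step 11 (key step). The danger lies in the basic medium: a slow fragmentation would leave time for loss of the mesylate by other routes, and the β,γ-unsaturated, β-alkoxy ketone can be consumed by double-bond migration, C11a epimerisation or β-elimination of O2. The fallback generates the alkoxide by desilylation instead of deprotonation. It sets out from 15 (obtained when step 9 is stopped before the carbonate treatment): mesylation (MeSO2Cl, pyridine) gives the C11 trimethylsilyl ether C9 mesylate F1. Anhydrous CsF in MeCN then cleaves the Si–O bond, and the alkoxide fragments as it is formed, without any external Brønsted base and without a free hydroxy mesylate. This returns to the route at 19.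

Step 5. The facial selectivity of the cuprate addition rests only on the conformational bias of the C7 quaternary centre and may be low, which would give the C4a epimer. The fallback replaces substrate control by catalyst control. It sets out from 6: rhodium-catalysed asymmetric 1,4-addition of (E)-2-ethoxyvinylboronic acid pinacol ester ([Rh(cod)Cl]2, the BINAP enantiomer that adds cis to the C7 methyl, aq. KOH, dioxane) gives the (E)-2-ethoxyvinyl ketone F2. Its kinetic enolate (LiN(i-Pr)2, −78 °C), which should form at the C11a methylene away from the quaternary carbon, is hydroxymethylated with formaldehyde to the hydroxy (E)-enol ether F3. Pyridinium p-toluenesulfonate then closes the acetal, and the route is rejoined at 10.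

Step 23. The elimination may give the (E)-alkene, which cannot close the dihydrofuran, and the base may epimerise C13 through the dienolate. The fallback fixes the geometry by a ring. It sets out from 32: removal of the C13 triethylsilyl group (HF·pyridine, then a trace of camphorsulfonic acid) lets O13 take over the acyl group and gives the β-hydroxy γ-lactone F4 with free C1 hydroxyl. Acetylation (Ac2O, Et3N, 4-dimethylaminopyridine) gives the diacetate F5, from which Et3N eliminates the β-acetoxy group to the butenolide acetate F6, in which C3 and C13 are necessarily cis. The aluminium hydride i-Bu2AlH (−78 °C) reduces the butenolide to the lactol and removes the acetate to give the lactol diol F7. Pyridinium p-toluenesulfonate closes the oxane through O2, and the route is rejoined at 37.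

Further compounds
F1 | step 11 | C11 trimethylsilyl ether C9 mesylate | C[Si](C)(C)O[C@@]12C[C@H](OS(C)(=O)=O)[C@@H]1[C@@](C)(O[Si](C)(C)C(C)(C)C)CC[C@@H]3C[C@@H](OCC)OC[C@@H]23
F2 | step 5 | (E)-2-ethoxyvinyl ketone (C4a set by the catalyst) | O=C1C[C@@](C)(O[Si](C)(C)C(C)(C)C)CC[C@H](/C=C/OCC)C1
F3 | step 5 | hydroxy (E)-enol ether ketone | O=C1C[C@@](C)(O[Si](C)(C)C(C)(C)C)CC[C@H](/C=C/OCC)[C@H]1CO
F4 | step 23 | β-hydroxy γ-lactone (O13–C3 ester) with free C1 hydroxyl | C=C1C/C=C\[C@@](C)(O[Si](C)(C)C(C)(C)C)CC[C@H](C2C(O)[C@H]([C@@H](O[Si](C)(C)C(C)(C)C)C(C)(C)O[Si](C)(C)C(C)(C)C)OC2=O)[C@H]1CO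
F5 | step 23 | C1/C12 diacetate of F4 | C=C1C/C=C\[C@@](C)(O[Si](C)(C)C(C)(C)C)CC[C@H](C2C(OC(C)=O)[C@H]([C@@H](O[Si](C)(C)C(C)(C)C)C(C)(C)O[Si](C)(C)C(C)(C)C)OC2=O)[C@H]1COC(C)=O
F6 | step 23 | butenolide C1 acetate | C=C1C/C=C\[C@@](C)(O[Si](C)(C)C(C)(C)C)CC[C@H](C2=C[C@H]([C@@H](O[Si](C)(C)C(C)(C)C)C(C)(C)O[Si](C)(C)C(C)(C)C)OC2=O)[C@H]1COC(C)=O
F7 | step 23 | 2,5-dihydrofuran-2-ol (lactol) with free C1 hydroxyl | C=C1C/C=C\[C@@](C)(O[Si](C)(C)C(C)(C)C)CC[C@H](C2=C[C@H]([C@@H](O[Si](C)(C)C(C)(C)C)C(C)(C)O[Si](C)(C)C(C)(C)C)OC2O)[C@H]1CO
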